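## Retrosynthetic overview

1. The target is two 2,2-dimethyl-2H-chromenes joined C6–C6'. Arene A with pyran A (O1, C2, C3, C4, C4a, C8a) carries the C8 prenyl group. Arene B with pyran B (primed atoms) carries the C8' hydroxyl.
2. Enabling feature: the chain C4a–C4–C3–C2(CH3)2 of pyran A is a prenyl group lacking two hydrogens, mirror-related to the C8 prenyl group across the O1–C8a···C6 axis of arene A, and O1 and O1' both stand para to the C6–C6' bond. Arene A is thus a masked symmetric 2,6-diprenyl-1,4-benzoquinone whose surplus oxidation level equals the unsaturation of pyran A, and O1' can stabilise a cation at C6.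
3. Key disconnections, all made good in one flask: O1–C2 (retro-oxa-6π) to a vinyl ortho-quinone methide; formal re-addition of water (H to C4, OH to C6) to a 4-aryl-para-quinol; C6–C6' to a 6-lithiochromene plus the quinone.
4. Fragment 1, the quinone: 4-methoxyphenol, double ortho-C-prenylation, oxidative demethylation. Fragment 2, the bromochromene: 5-bromo-2,3-dihydroxybenzaldehyde, isobutenyl Grignard addition with dehydrative closure, silylation.
5. Ring order: both benzene rings are bought (arene A travels as the quinone ring), pyran B closes in step 3, pyran A closes last in step 5, and step 6 only removes silicon.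

Key step: step 5

Assumption: the target is achiral, so no stereocontrol is needed. 5-Bromo-2,3-dihydroxybenzaldehyde and 2-methylprop-1-enylmagnesium bromide in THF are taken as catalogue chemicals.

## Route

Step 1
Reactants: 1 4-methoxyphenol; 2 prenyl bromide (1-bromo-3-methylbut-2-ene, 2.2 equiv)
Product: 3 4-methoxy-2,6-bis(3-methylbut-2-enyl)phenol
Conditions: NaH (2.2 equiv), toluene, 0 °C to 23 °C
Reagents that add atoms: none
Why: Ortho-selective phenoxide C-alkylation (SN2 on prenyl bromide by the ring carbon of a sodium contact ion pair in a non-polar solvent) should place prenyl groups on both free ortho carbons, because the para carbon is blocked by OMe and each rearomatised phenol is deprotonated again by the second equivalent of NaH; no stereocentre is formed.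

Step 2
Reactants: 3 4-methoxy-2,6-bis(3-methylbut-2-enyl)phenol
Product: 4 2,6-bis(3-methylbut-2-enyl)-1,4-benzoquinone
Conditions: PhI(OAc)2 (1.1 equiv), MeCN/H2O 4:1, 0 °C
Reagents that add atoms: water, O
Why: Hypervalent-iodine oxidative demethylation of a para-methoxyphenol, in which water adds to the methoxy-stabilised cation at the para carbon and the hemiketal loses methanol, is far faster than any attack on the trisubstituted alkenes; no stereocentre is formed.

Step 3
Reactants: 5 5-bromo-2,3-dihydroxybenzaldehyde; 6 2-methylprop-1-enylmagnesium bromide (3.3 equiv)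
Product: 9 6-bromo-2,2-dimethyl-2H-chromen-8-ol, via racemic carbinol 7 (not isolated), via hydroxy ortho-quinone methide 8 (not isolated)
Conditions: THF, 0 °C to 23 °C; aq NH4Cl; crude, PPTS (cat.), toluene, 80 °C
Reagents that add atoms: none
Why: Grignard 1,2-addition to the salicylaldehyde, then acid-catalysed dehydration of the ortho-hydroxybenzylic allylic alcohol to a vinyl ortho-quinone methide and oxa-6π electrocyclisation, is a standard salicylaldehyde-to-2H-chromene sequence in which only the oxygen ortho to the side chain can close, so the other stays as the C8' hydroxyl and the racemic carbinol centre of 7 is erased.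

Step 4
Reactants: 9 6-bromo-2,2-dimethyl-2H-chromen-8-ol
Product: 10 [(6-bromo-2,2-dimethyl-2H-chromen-8-yl)oxy](tert-butyl)dimethylsilane
Conditions: TBSCl (1.2 equiv), imidazole (2.5 equiv), DMF, 23 °C
Reagents that add atoms: tert-butyldimethylsilyl chloride, CC(C)(C)[Si](C)(C)Cl
Why: Standard imidazole-promoted silylation of a phenol gives an ether that tolerates n-BuLi at −78 °C and the acylating medium of step 5 and is later removed without acid; no stereocentre is formed.

Step 5
Reactants: 10 [(6-bromo-2,2-dimethyl-2H-chromen-8-yl)oxy](tert-butyl)dimethylsilane; 4 2,6-bis(3-methylbut-2-enyl)-1,4-benzoquinone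
Product: 16 O-TBS ether of the target, via aryllithium 11 (not isolated), via lithium quinolate 12 (not isolated), via quinol trifluoroacetate 13 (not isolated), via aryloxenium ion pair 14 (not isolated), via vinyl ortho-quinone methide 15 (not isolated)
Conditions: 10, n-BuLi (1.0 equiv), THF, −78 °C; transfer into 4 (1.05 equiv), THF, −78 °C; (CF3CO)2O (1.2 equiv), −78 °C; 2,6-lutidine (3 equiv), −78 °C to 23 °C; aq NaHCO3
Reagents that add atoms: none
Why: Proposed new method: aryllithium 11 should add 1,2 to the quinone carbonyl that lies between two CH groups (future C6), alkoxide 12 is acylated in place, and the tertiary, doubly allylic and benzylic trifluoroacetate 13 should ionise by alkyl–oxygen cleavage to the 4-aryl-aryloxenium ion pair 14, from which 2,6-lutidine removes a proton of one ring-bound CH2 (future C4) to give the vinyl ortho-quinone methide 15. The closest known reaction types are the 1,2-addition of organolithiums to 2,6-dialkyl-1,4-benzoquinones, the solvolytic ionisation of 4-aryl-para-quinol esters to aryloxenium ions, the loss of HX from 4-halo- and 4-acyloxycyclohexadienones to quinone methides, and the closure of the same type of vinyl ortho-quinone methide in DDQ cyclisations of ortho-prenylphenols and in the base-induced isomerisation of prenylquinones to chromenols; new is their merger into a redox-neutral dehydrative arylation–cyclisation. Pyran A, the only ring closed, forms by thermal disrotatory oxa-6π electrocyclisation of (Z)-15 (O1–C2 bond), which restores the aromaticity of arene A and so drains the preceding equilibria, the E isomer being fed in through reversible conjugate addition of trifluoroacetate. No stereocentre is created, since the carbinol carbon of 12 and 13 bears two identical ring arms and 16 is achiral. The step needs site selectivity between the two carbonyls (secured by the two flanking prenyl groups that shield the future C8a carbonyl), proton loss rather than 1,2-aryl shift or capture of the cation (secured by a buffered, non-nucleophilic medium in which the dienone oxygen is never protonated and by O1' on C8a', para to C6', which stabilises 14), and a single cyclisation (secured because the two prenyl groups are symmetry-equivalent and the one oxygen is consumed). No external oxidant is present, so arene B, both styrene-type alkenes and the surviving prenyl group are never exposed to oxidation.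

Step 6
Reactants: 16 O-TBS ether of the target
Product: 17 6-[2,2-dimethyl-8-(3-methylbut-2-enyl)-2H-chromen-6-yl]-2,2-dimethyl-2H-chromen-8-ol (CNP0158232.0)
Conditions: TBAF (1.1 equiv), AcOH (1.1 equiv), THF, 0 °C
Reagents that add atoms: none
Why: Fluoride-induced cleavage of the aryl silyl ether, driven by the Si–F bond and buffered with AcOH so that the phenoxide is protonated at once, leaves both chromenes and the prenyl group untouched; no stereocentre is involved.

## Compound list

1 | 4-methoxyphenol | COc1ccc(O)cc1 | starting material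
2 | prenyl bromide (1-bromo-3-methylbut-2-ene) | CC(C)=CCBr | starting material
3 | 4-methoxy-2,6-bis(3-methylbut-2-enyl)phenol | COc1cc(CC=C(C)C)c(O)c(CC=C(C)C)c1 | intermediate
4 | 2,6-bis(3-methylbut-2-enyl)-1,4-benzoquinone | CC(C)=CCC1=CC(=O)C=C(CC=C(C)C)C1=O | intermediate
5 | 5-bromo-2,3-dihydroxybenzaldehyde | O=Cc1cc(Br)cc(O)c1O | starting material
6 | 2-methylprop-1-enylmagnesium bromide | CC(C)=C[Mg]Br | starting material
7 | 5-bromo-3-(1-hydroxy-3-methylbut-2-enyl)benzene-1,2-diol (racemic, formed in the flask) | CC(C)=CC(O)c1cc(Br)cc(O)c1O | intermediate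
8 | (6Z)-4-bromo-2-hydroxy-6-(3-methylbut-2-enylidene)cyclohexa-2,4-dien-1-one (formed in the flask) | CC(C)=C/C=C1/C=C(Br)C=C(O)C1=O | intermediate
9 | 6-bromo-2,2-dimethyl-2H-chromen-8-ol | CC1(C)C=Cc2cc(Br)cc(O)c2O1 | intermediate
10 | [(6-bromo-2,2-dimethyl-2H-chromen-8-yl)oxy](tert-butyl)dimethylsilane | CC1(C)C=Cc2cc(Br)cc(O[Si](C)(C)C(C)(C)C)c2O1 | intermediate
11 | [8-(tert-butyldimethylsilyloxy)-2,2-dimethyl-2H-chromen-6-yl]lithium (formed in the flask) | CC1(C)C=Cc2cc([Li])cc(O[Si](C)(C)C(C)(C)C)c2O1 | intermediate
12 | lithium 1-[8-(tert-butyldimethylsilyloxy)-2,2-dimethyl-2H-chromen-6-yl]-3,5-bis(3-methylbut-2-enyl)-4-oxocyclohexa-2,5-dien-1-olate (formed in the flask) | CC(C)=CCC1=CC(O[Li])(c2cc3C=CC(C)(C)Oc3c(O[Si](C)(C)C(C)(C)C)c2)C=C(CC=C(C)C)C1=O | intermediate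
13 | 1-[8-(tert-butyldimethylsilyloxy)-2,2-dimethyl-2H-chromen-6-yl]-3,5-bis(3-methylbut-2-enyl)-4-oxocyclohexa-2,5-dien-1-yl trifluoroacetate (formed in the flask) | CC(C)=CCC1=CC(OC(=O)C(F)(F)F)(c2cc3C=CC(C)(C)Oc3c(O[Si](C)(C)C(C)(C)C)c2)C=C(CC=C(C)C)C1=O | intermediate
14 | 4-aryl-2,6-diprenyl-aryloxenium (4-oxocyclohexa-2,5-dienyl) cation, trifluoroacetate ion pair (formed in the flask) | CC(C)=CCC1=C[C+](c2cc3C=CC(C)(C)Oc3c(O[Si](C)(C)C(C)(C)C)c2)C=C(CC=C(C)C)C1=O.[O-]C(=O)C(F)(F)F | intermediate
15 | (6Z)-4-[8-(tert-butyldimethylsilyloxy)-2,2-dimethyl-2H-chromen-6-yl]-2-(3-methylbut-2-enyl)-6-(3-methylbut-2-enylidene)cyclohexa-2,4-dien-1-one (formed in the flask) | CC(C)=C/C=C1/C=C(c2cc3C=CC(C)(C)Oc3c(O[Si](C)(C)C(C)(C)C)c2)C=C(CC=C(C)C)C1=O | intermediate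
16 | tert-butyl({6-[2,2-dimethyl-8-(3-methylbut-2-enyl)-2H-chromen-6-yl]-2,2-dimethyl-2H-chromen-8-yl}oxy)dimethylsilane (O-TBS ether of the target) | CC(C)=CCc1cc(-c2cc(O[Si](C)(C)C(C)(C)C)c3c(c2)C=CC(C)(C)O3)cc2c1OC(C)(C)C=C2 | intermediate
17 | 6-[2,2-dimethyl-8-(3-methylbut-2-enyl)-2H-chromen-6-yl]-2,2-dimethyl-2H-chromen-8-ol (CNP0158232.0) | CC(C)=CCc1cc(-c2cc(O)c3c(c2)C=CC(C)(C)O3)cc2c1OC(C)(C)C=C2 | target

## Step count and risks

Total step count: 6. Longest linear sequence: 4 steps (1, 2, 5, 6 or 3, 4, 5, 6).

**Step 5.**
- In the addition, proton abstraction from the doubly allylic CH2 groups of the quinone or electron transfer may compete with carbonyl attack.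
- After acylation, ionisation may be sluggish in THF.
- A 1,2-aryl migration along the dienone–phenol pathway may intervene.
- Pyran B may open by dealkylation from the oxocarbenium form of the cation instead of the benzylic proton being lost.

The fallback uses only known chemistry, sets out from 10 and 2, and comes back at 16. Bromine–lithium exchange on 10 (n-BuLi, THF, −78 °C, through 11) and quenching with 2-isopropoxy-4,4,5,5-tetramethyl-1,3,2-dioxaborolane should give the chromenyl pinacol boronate F1. Purchased 4-bromophenol is prenylated twice with 2 under the conditions of step 1 to 4-bromo-2,6-bis(3-methylbut-2-enyl)phenol F2. Suzuki–Miyaura coupling of the two (Pd(PPh3)4, K3PO4, toluene/H2O, 80 °C) should give the 4-aryl-2,6-diprenylphenol F3. DDQ (1.05 equiv, toluene, 80 °C), the established dehydrogenative cyclisation of ortho-prenylphenols, then passes through 15 to 16.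

**Step 1.** O-alkylation, an incomplete second alkylation and geminal dialkylation with dearomatisation may erode the selectivity for the 2,6-pattern. The fallback sets out from 1 and comes back at 3. Dibromination (Br2, 2 equiv, CH2Cl2, 0 °C), directed by the hydroxyl group, should give 2,6-dibromo-4-methoxyphenol F4. A double Stille coupling with tributyl(3-methylbut-2-enyl)stannane (Pd(PPh3)4, DMF, 100 °C) then sets both linear prenyl groups at defined carbons and delivers 3.

**Step 3.** Precipitation of the magnesium catecholate may stall the addition, and the hydroxy ortho-quinone methide may oligomerise or tautomerise to the ortho-quinone and decay before it closes. The fallback sets out from 5 and comes back at 9. Wittig olefination–lactonisation with Ph3P=CHCO2Et in N,N-diethylaniline at reflux should give 6-bromo-8-hydroxycoumarin F5. Excess MeMgBr (THF, 0 °C to 23 °C) opens the lactone by double 1,2-addition to 5-bromo-3-[(Z)-3-hydroxy-3-methylbut-1-enyl]benzene-1,2-diol F6. Its Z alkene is inherited from the ring, and it cyclodehydrates with PPTS in toluene to 9.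

## Further compounds

F1 | step 5 | tert-butyl{[2,2-dimethyl-6-(4,4,5,5-tetramethyl-1,3,2-dioxaborolan-2-yl)-2H-chromen-8-yl]oxy}dimethylsilane | CC1(C)C=Cc2cc(B3OC(C)(C)C(C)(C)O3)cc(O[Si](C)(C)C(C)(C)C)c2O1
F2 | step 5 | 4-bromo-2,6-bis(3-methylbut-2-enyl)phenol | CC(C)=CCc1cc(Br)cc(CC=C(C)C)c1O
F3 | step 5 | 4-[8-(tert-butyldimethylsilyloxy)-2,2-dimethyl-2H-chromen-6-yl]-2,6-bis(3-methylbut-2-enyl)phenol | CC(C)=CCc1cc(-c2cc3C=CC(C)(C)Oc3c(O[Si](C)(C)C(C)(C)C)c2)cc(CC=C(C)C)c1O
F4 | step 1 | 2,6-dibromo-4-methoxyphenol | COc1cc(Br)c(O)c(Br)c1
F5 | step 3 | 6-bromo-8-hydroxycoumarin | O=C1C=Cc2cc(Br)cc(O)c2O1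
F6 | step 3 | 5-bromo-3-[(Z)-3-hydroxy-3-methylbut-1-enyl]benzene-1,2-diol | CC(C)(O)/C=C\c1cc(Br)cc(O)c1O
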